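C2, C3 and C4 of the furanone, the only ring, form a latent cyclopropenone. Its strained C2–C4 bond is exchanged for the O1–C5 unit of bromal, which brings C6 along as CBr3 at the correct oxidation level.
Numbering: ring O1–C2(=O)–C3(side chain)–C4(Br)–C5, exocyclic C6Br2, carbinol carbon C1'.
Disconnections, backwards: O–Si cleavage; C4–Br (Br2 addition to C3=C4, then loss of HBr); C5=C6 (loss of HBr from the 5-CBr3 butenolide); C4–C5 and O1–C2 (phosphine-triggered (3+2) annulation, which closes the ring).
The cyclopropenone comes from the silyl ether of (R)-hex-1-yn-3-ol and difluorocarbene. C1' is set by lipase resolution of the racemic alcohol and no later step breaks a bond at it.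

Key step: step 4

Assumption: the lipase follows the Kazlauskas rule for 1 (ethynyl smaller than propyl); the sense and level of enrichment of 2 are to be confirmed (Mosher ester, chiral GC) before step 2.

Step 1
Reactants: 1 rac-hex-1-yn-3-ol
Product: 2 (R)-hex-1-yn-3-ol
Conditions: Novozym 435 (immobilised Candida antarctica lipase B), vinyl acetate, MTBE, 30 °C, run past half conversion; chromatography
Reagents that add atoms: none
Why: Lipase-catalysed kinetic resolution (irreversible transesterification): by the Kazlauskas rule, ethynyl being the smaller and propyl the larger group, the (S)-alcohol should be acetylated and the slow-reacting (R)-alcohol left behind, so that the only stereocentre of the target (C1') is secured here and its enantiopurity can be raised by running past half conversion.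

Step 2
Reactants: 2 (R)-hex-1-yn-3-ol
Product: 3 (R)-tert-butyl(hex-1-yn-3-yloxy)dimethylsilane
Conditions: TBSCl, imidazole, DMF, 0 °C to rt
Reagents that add atoms: tert-butyldimethylsilyl chloride, CC(C)(C)[Si](C)(C)Cl
Why: Standard imidazole-promoted O-silylation, which leaves the C1'–O bond and hence the configuration untouched and turns the hydroxyl group into a bulky, poorly leaving ether that survives carbene, phosphine, amine and bromine.

Step 3
Reactants: 3 (R)-tert-butyl(hex-1-yn-3-yloxy)dimethylsilane, 4 (trifluoromethyl)trimethylsilane
Product: 6 (R)-2-[1-(tert-butyldimethylsilyloxy)butyl]cycloprop-2-en-1-one, via difluorocyclopropene 5 (not isolated)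
Conditions: 4 (2.5 equiv), NaI (2.2 equiv), THF, sealed tube, 110 °C; then wet silica gel, CH2Cl2, rt
Reagents that add atoms: water, O
Why: [2+1] cycloaddition of difluorocarbene (released from 4 by iodide) to the terminal alkyne followed by hydrolysis of the gem-difluorocyclopropene through a fluorocyclopropenylium ion, the established route from terminal alkynes to monosubstituted cyclopropenones, under near-neutral conditions that spare the silyl ether and C1'.

Step 4
Reactants: 6 (R)-2-[1-(tert-butyldimethylsilyloxy)butyl]cycloprop-2-en-1-one, 7 tribromoacetaldehyde (bromal)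
Product: 10 3-[(R)-1-(tert-butyldimethylsilyloxy)butyl]-5-(tribromomethyl)furan-2(5H)-one (C5 epimers), via ketenyl ylide 8 (not isolated), via phosphonio enolate 9 (not isolated)
Conditions: PPh3 (20 mol%), 6 (1.5 equiv), 4 Å molecular sieves, toluene, 0 °C, dark; freshly distilled 7 (1.0 equiv) in toluene added over several hours by syringe pump
Reagents that add atoms: none
Why: PPh3 adds in conjugate fashion to the unsubstituted ring carbon of 6 (the future C4), and relief of ring strain breaks the C2–C4 bond to give the ketenyl ylide 8, O=C2=C3(R)–C4H=PPh3. The ylide carbon C4 attacks the very electrophilic carbonyl carbon of 7 (C4–C5), as stabilised ylides do with trihaloacetaldehydes in Wittig olefinations, and the alkoxide O1 closes the furanone ring by 5-exo-dig addition to the ketene carbon C2 (O1–C2) faster than it can reach phosphorus, giving 9, whose enolate expels PPh3 in an E1cB step and sets up C3=C4. The closest known reaction type is the phosphine-catalysed (3+2) annulation of cyclopropenones with aldehydes to butenolides, applied here to bromal, a partner that has not yet been tried. The new stereocentre C5 is not controlled, since the remote C1' centre should exert little bias, and this is harmless because C5 becomes sp2 in step 5, while C1' takes no part in the reaction. The regioselectivity that places the side chain on C3 rests on the steric bias of 6, whose CH carbon is far more accessible than the carbon bearing the branched silyloxyalkyl group. The chemoselectivity of phosphorus for carbon over bromine (Appel- or Perkow-type halophilic attack on CBr3) is to be secured by a low stationary concentration of 7 against an excess of the strained acceptor 6, by a triarylphosphine of modest halophilicity and by an apolar solvent at low temperature.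

Step 5
Reactants: 10 3-[(R)-1-(tert-butyldimethylsilyloxy)butyl]-5-(tribromomethyl)furan-2(5H)-one
Product: 11 3-[(R)-1-(tert-butyldimethylsilyloxy)butyl]-5-(dibromomethylene)furan-2(5H)-one
Conditions: Et3N (1.2 equiv), CH2Cl2, 0 °C, dark
Reagents that add atoms: none
Why: E1cB dehydrobromination, the usual base-induced β-elimination route to γ-alkylidenebutenolides: C5–H is the vinylogously acidic γ-proton of the butenolide and the 2-oxidofuran formed expels bromide from the neighbouring CBr3 group, so both C5 epimers converge on one compound with C5=C6Br2, and doing this before the bromination makes C4 allylic for step 6.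

Step 6
Reactants: 11 3-[(R)-1-(tert-butyldimethylsilyloxy)butyl]-5-(dibromomethylene)furan-2(5H)-one
Product: 13 4-bromo-3-[(R)-1-(tert-butyldimethylsilyloxy)butyl]-5-(dibromomethylene)furan-2(5H)-one, via tetrabromide 12 (not isolated)
Conditions: Br2 (1.1 equiv), CH2Cl2, 0 °C to rt, dark; evaporation; then DBU (1.1 equiv), CH2Cl2, −40 to 0 °C
Reagents that add atoms: bromine, BrBr
Why: Bromine addition followed by dehydrobromination, the sequence used for vinylic bromination of butenolides and of α-alkyl-α,β-unsaturated acids: C6 is already fully brominated and hindered, so Br2 should add to C3=C4 through a bromonium ion opened at the allylic C4, and because C3 carries no hydrogen the base can only take C4–H, which is acidified by its own bromine and by the C5=C6Br2 unit, and expel the tertiary C3 bromide in an E1cB-like step that needs no anti-periplanar alignment and leaves Br on C4.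

Step 7
Reactants: 13 4-bromo-3-[(R)-1-(tert-butyldimethylsilyloxy)butyl]-5-(dibromomethylene)furan-2(5H)-one
Product: 14 4-bromo-5-(dibromomethylene)-3-[(R)-1-hydroxybutyl]furan-2(5H)-one (CNP0138117.1)
Conditions: 48% aq HF, MeCN, 0 °C to rt (plastic vessel)
Reagents that add atoms: none
Why: Acidic fluoride-mediated desilylation, chosen because the bromodienyl lactone tolerates acid but not basic fluoride or hydroxide; only the O–Si bond is cleaved, so C1' keeps the (R) configuration of the target.

Compound list
1 | rac-hex-1-yn-3-ol | CCCC(O)C#C | starting material
2 | (R)-hex-1-yn-3-ol | CCC[C@@H](O)C#C | intermediate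
3 | (R)-tert-butyl(hex-1-yn-3-yloxy)dimethylsilane | CCC[C@@H](O[Si](C)(C)C(C)(C)C)C#C | intermediate
4 | (trifluoromethyl)trimethylsilane | C[Si](C)(C)C(F)(F)F | starting material
5 | (R)-tert-butyl[1-(3,3-difluorocycloprop-1-en-1-yl)butoxy]dimethylsilane | CCC[C@@H](O[Si](C)(C)C(C)(C)C)C1=CC1(F)F | intermediate
6 | (R)-2-[1-(tert-butyldimethylsilyloxy)butyl]cycloprop-2-en-1-one | CCC[C@@H](O[Si](C)(C)C(C)(C)C)C1=CC1=O | intermediate
7 | tribromoacetaldehyde (bromal) | O=CC(Br)(Br)Br | starting material
8 | 2-[(R)-1-(tert-butyldimethylsilyloxy)butyl]-3-(triphenylphosphoranylidene)prop-1-en-1-one (ketenyl ylide) | CCC[C@@H](O[Si](C)(C)C(C)(C)C)C(=C=O)C=P(c1ccccc1)(c1ccccc1)c1ccccc1 | intermediate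
9 | 3-[(R)-1-(tert-butyldimethylsilyloxy)butyl]-5-(tribromomethyl)-4-(triphenylphosphonio)-4,5-dihydrofuran-2-olate | CCC[C@@H](O[Si](C)(C)C(C)(C)C)C1=C([O-])OC(C(Br)(Br)Br)C1[P+](c1ccccc1)(c1ccccc1)c1ccccc1 | intermediate
10 | 3-[(R)-1-(tert-butyldimethylsilyloxy)butyl]-5-(tribromomethyl)furan-2(5H)-one, C5 epimers | CCC[C@@H](O[Si](C)(C)C(C)(C)C)C1=CC(C(Br)(Br)Br)OC1=O | intermediate
11 | 3-[(R)-1-(tert-butyldimethylsilyloxy)butyl]-5-(dibromomethylene)furan-2(5H)-one | CCC[C@@H](O[Si](C)(C)C(C)(C)C)C1=CC(=C(Br)Br)OC1=O | intermediate
12 | trans-3,4-dibromo-3-[(R)-1-(tert-butyldimethylsilyloxy)butyl]-5-(dibromomethylene)dihydrofuran-2(3H)-one, diastereomers at C3/C4 | CCC[C@@H](O[Si](C)(C)C(C)(C)C)C1(Br)C(Br)C(=C(Br)Br)OC1=O | intermediate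
13 | 4-bromo-3-[(R)-1-(tert-butyldimethylsilyloxy)butyl]-5-(dibromomethylene)furan-2(5H)-one | CCC[C@@H](O[Si](C)(C)C(C)(C)C)C1=C(Br)C(=C(Br)Br)OC1=O | intermediate
14 | 4-bromo-5-(dibromomethylene)-3-[(R)-1-hydroxybutyl]furan-2(5H)-one | CCC[C@@H](O)C1=C(Br)C(=C(Br)Br)OC1=O | target

Total step count: 7. Longest linear sequence: 7 steps (1 to 14).

Steps most likely to fail

Step 4.
- The phosphine, or the ylide carbon, may attack a bromine of the CBr3 group instead of carbon, which drains catalyst and aldehyde.
- The ketenyl ylide may condense with further cyclopropenone while it waits for the aldehyde.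
- The basic ylide may trigger premature loss of HBr from the product, and this acid then quenches the ylide.

The fallback builds the ring by carbonylation and brings in C6 by olefination. It sets out from 3 and comes back at 11. Oxidative dicarbonylation of the terminal alkyne (PdI2, KI, CO/air, aqueous dioxane, 80 °C) should give the maleic anhydride 3-[(R)-1-(tert-butyldimethylsilyloxy)butyl]furan-2,5-dione F1, in which the two alkyne carbons are again C3 and C4. Ramirez dibromo-olefination with preformed Ph3P=CBr2 (CBr4, PPh3, Zn, CH2Cl2, stirred before F1 is added so that no free phosphine can add to C4) should then take place at the carbonyl group remote from the branched side chain. This is the usual outcome of Wittig-type olefination of hindered unsymmetrical cyclic anhydrides, and it gives 11 directly.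

Step 6.
- Bromine may add in the 1,4 sense (C3 and C6), or only sluggishly, to the crowded, electron-poor diene.
- The adduct may lose Br2 instead of HBr when base is added.
- Elimination may run towards C1'–H and erode the stereocentre.

A 1,4-adduct is not necessarily lost. A bromide-mediated SN2′ allylic shift from CBr3–C5=C4 to C6Br2=C5–C4Br would lead to 12.

The fallback changes the order of events. It sets out from 10 and comes back at 12, and so at 13. Bromine is added to 10 while C3=C4 is the only alkene, so only one mode of addition exists (Br2, CH2Cl2, rt, dark). This gives 3,4-dibromo-3-[(R)-1-(tert-butyldimethylsilyloxy)butyl]-5-(tribromomethyl)dihydrofuran-2(3H)-one F2. DBU (2.5 equiv, CH2Cl2, −20 °C to rt) should first remove C5–H together with one C6 bromide by anti E2, which free rotation of the CBr3 group allows. This produces 12, which loses the second HBr as in step 6.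

Step 1. The lipase may discriminate poorly between the ethynyl and propyl groups. The enrichment would then be insufficient, or much material would be lost at the high conversion needed.

The fallback sets C1' by reagent-controlled reduction. It sets out from 1 and comes back at 2. Oxidation (MnO2, CH2Cl2, rt) gives hex-1-yn-3-one F3. Midland reduction with (R)-Alpine-Borane (B-isopinocampheyl-9-borabicyclo[3.3.1]nonane from (+)-α-pinene, neat, rt, then ethanolamine work-up) should deliver hydride through the boat-like six-membered transition state, with the slim ethynyl group next to the pinanyl methyl group, to give the (R)-propargylic alcohol 2.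

Further compounds
F1 | step 4 | 3-[(R)-1-(tert-butyldimethylsilyloxy)butyl]furan-2,5-dione | CCC[C@@H](O[Si](C)(C)C(C)(C)C)C1=CC(=O)OC1=O
F2 | step 6 | 3,4-dibromo-3-[(R)-1-(tert-butyldimethylsilyloxy)butyl]-5-(tribromomethyl)dihydrofuran-2(3H)-one | CCC[C@@H](O[Si](C)(C)C(C)(C)C)C1(Br)C(Br)C(C(Br)(Br)Br)OC1=O
F3 | step 1 | hex-1-yn-3-one | CCCC(=O)C#C
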